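**Assumption:** 4,4-dimethoxybut-3-en-2-one (7) is taken to be a purchasable reagent. The target has no stereocentre, so nothing has to be assumed about configuration.

## Analysis of the target

The target is a depside: two separate benzene rings, not fused, joined by a single aryl ester. Ring A is a 2,4-dihydroxy-6-pentylbenzoyl unit. Ring B is a 2-hydroxy-6-propylbenzoic acid whose C4 oxygen carries the ring A acyl group (ring B numbering: C1 bears the carboxyl group, C2 the free hydroxyl, C4 the acylated oxygen, C6 the propyl chain). There is no stereocentre, so the whole problem is one of regiochemistry and functional-group differentiation. The central aryl ester is cleaved by hydroxide, alkoxides and amines, so no saponification is allowed once it exists. The free salicylic acid of ring B can decarboxylate in hot acid, and the three phenols are sensitive to oxidants. The difficulty lies in telling apart the two ring B oxygens (O4 acylated, O2 free) and the two carboxyl carbons (one esterified, one free), and in removing every protecting group at the end without touching the central ester. The strategy rests on one feature of ring B: C1 (carboxyl) and C6 (propyl) are adjacent and map onto an alk-2-ynoate, while C2 to C5 with oxygen on C2 and C4 map onto a 1,1,3-trioxygenated butadiene. Because O4 is the acylated oxygen, it can enter as the enol-ester oxygen of that diene, so the depside ester is in place before ring B exists.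

## Retrosynthetic reasoning

**15 to 14.** The last bond cut is the O–CH3 bond on the C2 oxygen of ring B. The benzannulation that builds ring B can only deliver this oxygen as a methyl ether. A boron trihalide removes the methyl group through a six-membered chelate with the neighbouring carboxyl group. With this operation last, 14 contains no other ether, so no selectivity between ethers is needed. The forward reaction only has to spare the depside ester and avoid decarboxylation.

**14 to 13.** Three benzyl–oxygen bonds are restored: two on the ring A phenols and one on the ring B carboxyl group. Hydrogenolysis removes all three under neutral conditions that leave the aryl ester untouched. It is placed before the demethylation because a boron trihalide would also attack aryl benzyl ethers, the chelated ortho one first. The benzyl cations set free would then sit next to two electron-rich rings.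

**13 to 9 and 11 (through 12).** This is the key disconnection. Ring B is opened at C1–C2 and C5–C6. C1 and C6, with carboxyl and propyl, go back to alkynoate 11. C2 to C5 go back to diene 9, whose C3 oxygen already carries the ring A acyl group. Cutting here removes the need to distinguish O2 from O4 by a selective acylation, and it joins the two halves in the same step that creates ring B. The forward reaction must be regioselective, with the acetal carbon bonding to the ester-bearing alkyne carbon. The enol ester must survive heating. Cycloadduct 12 must lose one methoxy group as the alcohol to become aromatic.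

**9 to 6 and 7 (through 8).** The enol ester C(acyl)–O bond is cut, which leads back to acid chloride 6 and the dienolate 8 of ketone 7. Ketone 7 has only one enolizable position, its methyl group, so the enolate is unambiguous. The forward reaction must acylate on oxygen and not on carbon. A potassium counter-ion and the two ortho substituents of 6 both favour oxygen.

**6 back to 1 (through 5, 4, 3).** The acid chloride comes from acid 5, the acid from aldehyde 4 by oxidation, the aldehyde from 3 by O-benzylation, and 3 from olivetol 1 by formylation. The carbonyl carbon is introduced as a formyl group and not directly as a carboxyl group for two reasons. Electrophilic formylation of 1 goes reliably to the position para to one hydroxyl and ortho to the other. The sequence also avoids saponifying a doubly ortho-substituted benzoate.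

**11 to 10.** The benzyl–oxygen bond of the ester is cut, leading back to acid 10. A benzyl ester is chosen so that the ring B carboxyl group is freed in the same hydrogenolysis as the ring A phenols.

## Alternatives that were turned down

**Alternative 1:** Ring B is cut at C1–C6 and C2–C3. In the forward direction dibenzyl malonate A1 adds in a Michael sense to (E)-hept-3-en-2-one A2. The methyl ketone enolate then closes onto one ester in a Claisen step, giving benzyl 2,4-dioxo-6-propylcyclohexane-1-carboxylate A3. Dehydrogenation would give benzyl 2,4-dihydroxy-6-propylbenzoate A4, which would be acylated on O4 with 6 and then hydrogenolysed.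
- In its favour: every step is a known reaction type on this substrate class, the materials are cheap, and the C2 oxygen arrives as a free phenol, so no demethylation is needed.
- Against it: A3 is at the wrong oxidation level, and aromatizing it with a halogen or a quinone risks substitution at the electron-rich C3 and C5 positions of A4. The depside bond is then made by esterifying a hindered acid chloride with a diphenol, so the O4/O2 selectivity depends only on the hydrogen bond of O2 to the ester.
- Comparison: this route is more reliable and about one step shorter than the chosen one. The chosen route offers in exchange a ring B that is formed aromatic, with the acyl group fixed on O4 by construction and not by a selectivity.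

**Alternative 2:** The ring A carbonyl is cut on both sides. In the forward direction 1,5-bis(benzyloxy)-2-iodo-3-pentylbenzene A5, carbon monoxide and the diphenol A4 would be joined by Pd(OAc)2, a bisphosphine and an amine base. The product would be benzyl 4-{[2,4-bis(benzyloxy)-6-pentylbenzoyl]oxy}-2-hydroxy-6-propylbenzoate A6.
- In its favour: the ring A acid and its chloride are not needed, A5 is two steps from 1, and A6 needs only hydrogenolysis.
- Against it: the acylpalladium intermediate is flanked by two ortho substituents. A phenoxide is a weak nucleophile toward it, so reduction of the carbon–iodine bond and direct aryl ether formation can compete. Ring B (A4) must still be made separately, for example by alternative 1, so nothing is saved in step count.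
- Comparison: the endgame is stronger than in the chosen route. The chosen route makes ring B and the linkage in one operation and needs no separate ring B synthesis and no carbon monoxide.

**Alternative 3:** Ring A is cut at its C1–C6 bond (C2–C7 of the acyl chain). In the forward direction benzyl 2-(benzyloxy)-6-propyl-4-[(3,5,7-trioxododecanoyl)oxy]benzoate A7 would undergo an intramolecular aldol addition of C2 onto the C7 ketone. Dehydration and enolization would give benzyl 2-(benzyloxy)-4-[(2,4-dihydroxy-6-pentylbenzoyl)oxy]-6-propylbenzoate A8.
- In its favour: it mirrors the biosynthesis, ring A needs no protecting groups, and only a hydrogenolysis follows.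
- Against it: A7 is an aryl ester, which is an activated acyl donor, and it has three enolizable ketones. Attack of the C5 enol oxygen on C1 would expel the ring B phenoxide and give a 4-hydroxy-2-pyrone. A Claisen closure of C6 onto C1 would give an acylphloroglucinol. Both destroy the depside link. A7 would also be laborious to prepare and to handle.
- Comparison: it shares with the chosen route the idea of having the ester in place before a ring is closed. The chosen route closes the ring by a cycloaddition with a single bonding pattern and has no competing closure modes.

Key step: step 7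

## Route

**Step 1**
Reactants: 1 olivetol (5-pentylbenzene-1,3-diol)
Product: 3 2,4-dihydroxy-6-pentylbenzaldehyde, via iminium chloride 2 (not isolated)
Conditions: POCl3, DMF, 0 °C to rt; then H2O, 50 °C
Reagents that add atoms: N,N-dimethylformamide, CN(C)C=O; water, O
Why: Vilsmeier–Haack formylation of a 5-alkylresorcinol should go to the ring position para to one hydroxyl and ortho to the other, which is less crowded than the position between the two hydroxyls; hydrolysis of iminium salt 2 on work-up releases the aldehyde.

**Step 2**
Reactants: 3 2,4-dihydroxy-6-pentylbenzaldehyde
Product: 4 2,4-bis(benzyloxy)-6-pentylbenzaldehyde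
Conditions: BnBr (2.5 equiv), K2CO3, DMF, 70 °C
Reagents that add atoms: benzyl bromide, BrCc1ccccc1
Why: Williamson ether synthesis on both phenols; warming is needed because the ortho hydroxyl is hydrogen-bonded to the aldehyde.

**Step 3**
Reactants: 4 2,4-bis(benzyloxy)-6-pentylbenzaldehyde
Product: 5 2,4-bis(benzyloxy)-6-pentylbenzoic acid
Conditions: NaClO2, NaH2PO4, 2-methylbut-2-ene (excess), t-BuOH/THF/H2O, 0 °C to rt
Reagents that add atoms: sodium chlorite, [Na+].[O-]Cl=O
Why: Pinnick oxidation converts the hindered aldehyde to the acid under mildly acidic conditions that leave the benzyl ethers alone; the alkene scavenger takes up hypochlorous acid so that the electron-rich ring is not chlorinated.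

**Step 4**
Reactants: 5 2,4-bis(benzyloxy)-6-pentylbenzoic acid
Product: 6 2,4-bis(benzyloxy)-6-pentylbenzoyl chloride
Conditions: (COCl)2, DMF (cat.), CH2Cl2, 0 °C to rt; evaporate, use crude
Reagents that add atoms: oxalyl chloride, O=C(Cl)C(=O)Cl
Why: Acid chloride formation through the chloroiminium catalyst formed from DMF; the by-products are gases, so the moisture-sensitive product needs no purification.

**Step 5**
Reactants: 7 4,4-dimethoxybut-3-en-2-one; 6 2,4-bis(benzyloxy)-6-pentylbenzoyl chloride
Product: 9 4,4-dimethoxybuta-1,3-dien-2-yl 2,4-bis(benzyloxy)-6-pentylbenzoate, via potassium dienolate 8 (not isolated)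
Conditions: 7, KN(SiMe3)2, THF, −78 °C; cannulate into 6, THF, −78 to 0 °C; non-aqueous work-up (hexane, Et3N, filtration), use crude
Reagents that add atoms: none
Why: Deprotonation of the only enolizable position of 7 gives cross-conjugated dienolate 8, the same enolate that is routinely trapped on oxygen by silyl chlorides; O-acylation of an enolate by an acid chloride is favoured here by the loosely bound potassium ion, by inverse addition, and by the two ortho substituents of 6, which disfavour C-acylation and later acyl transfer.

**Step 6**
Reactants: 10 hex-2-ynoic acid
Product: 11 benzyl hex-2-ynoate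
Conditions: BnBr, K2CO3, DMF, rt
Reagents that add atoms: benzyl bromide, BrCc1ccccc1
Why: O-alkylation of the carboxylate with a benzylic halide; the weak base at room temperature should not isomerize the ynoate to the allenoate.

**Step 7**
Reactants: 9 4,4-dimethoxybuta-1,3-dien-2-yl 2,4-bis(benzyloxy)-6-pentylbenzoate; 11 benzyl hex-2-ynoate
Product: 13 benzyl 4-{[2,4-bis(benzyloxy)-6-pentylbenzoyl]oxy}-2-methoxy-6-propylbenzoate, via cyclohexadiene ketal 12 (not isolated)
Conditions: 11 (3 equiv), PhMe (concentrated), 2,6-di-tert-butyl-4-methylphenol (cat.), sealed tube, 130 °C; then SiO2, CH2Cl2, rt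
Reagents that add atoms: none
Why: Proposed new method: the ketene acetal terminus and the 3-acyloxy group both raise the HOMO coefficient at the CH2 terminus of 9, so an asynchronous normal-demand [4+2] cycloaddition should begin with bonding of that carbon to the propyl-bearing beta carbon of 11 and end with bonding of the acetal carbon to the alpha carbon, forming ring B bonds C5–C6 and C1–C2 and giving cyclohexa-1,4-diene ketal 12. Ring B is thus closed as a six-membered carbocycle in an intermolecular [4+2] mode, and 1,4-elimination of methanol from 12 (one acetal methoxy group and one hydrogen of the ring CH2) is driven by aromatization and leaves the second methoxy group on C2. The closest known reaction type is the Diels–Alder and aromatization sequence of 1,1-dimethoxy-3-(silyloxy)buta-1,3-dienes with alk-2-ynoates, which gives 4-oxygenated 2-methoxy-6-alkylbenzoates in the same orientation; the change here is an aroyloxy group in place of the silyloxy group. No stereocentre is formed, since the two sp3 ring carbons of 12 are not stereogenic and become sp2 on aromatization. The selectivity needed is regiochemical (methoxy carbon next to the ester-bearing carbon, propyl next to the former CH2 carbon), and it is secured by the 1,1-dimethoxy terminus, which polarizes the diene more strongly than the enol ester and in the same sense. The enol ester is a weaker donor than a silyl enol ether, hence the higher temperature and the excess of 11; the ester carbonyl of 9 lies between a pentyl and a benzyloxy group, which should suppress intermolecular acyl transfer during heating. Acid is kept out until the cycloaddition is complete, because the ketene acetal would otherwise hydrolyse.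

**Step 8**
Reactants: 13 benzyl 4-{[2,4-bis(benzyloxy)-6-pentylbenzoyl]oxy}-2-methoxy-6-propylbenzoate
Product: 14 4-[(2,4-dihydroxy-6-pentylbenzoyl)oxy]-2-methoxy-6-propylbenzoic acid
Conditions: H2 (1 atm), 10% Pd/C, EtOAc, rt
Reagents that add atoms: none
Why: Catalytic hydrogenolysis removes the two aryl benzyl ethers and the benzyl ester under neutral conditions; the aryl ester, the methyl ether and both arenes are inert to it.

**Step 9**
Reactants: 14 4-[(2,4-dihydroxy-6-pentylbenzoyl)oxy]-2-methoxy-6-propylbenzoic acid
Product: 15 2-hydroxy-4-[(2,4-dihydroxy-6-pentylbenzoyl)oxy]-6-propylbenzoic acid (CNP0324314.0)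
Conditions: BCl3 (5 equiv), CH2Cl2, −78 to 0 °C; then ice-water
Reagents that add atoms: none
Why: Chelation-directed ether cleavage: the boron bound to the carboxyl group coordinates the ortho methoxy oxygen in a six-membered ring and chloride removes the methyl group by an SN2 attack; the hindered depside ester and the phenols (held as borates until hydrolysis) should be unaffected at 0 °C.

## Compound list

1 | olivetol (5-pentylbenzene-1,3-diol) | CCCCCc1cc(O)cc(O)c1 | starting material
2 | N-[(2,4-dihydroxy-6-pentylphenyl)methylidene]-N-methylmethanaminium chloride | CCCCCc1cc(O)cc(O)c1C=[N+](C)C.[Cl-] | intermediate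
3 | 2,4-dihydroxy-6-pentylbenzaldehyde | CCCCCc1cc(O)cc(O)c1C=O | intermediate
4 | 2,4-bis(benzyloxy)-6-pentylbenzaldehyde | CCCCCc1cc(OCc2ccccc2)cc(OCc2ccccc2)c1C=O | intermediate
5 | 2,4-bis(benzyloxy)-6-pentylbenzoic acid | CCCCCc1cc(OCc2ccccc2)cc(OCc2ccccc2)c1C(=O)O | intermediate
6 | 2,4-bis(benzyloxy)-6-pentylbenzoyl chloride | CCCCCc1cc(OCc2ccccc2)cc(OCc2ccccc2)c1C(=O)Cl | intermediate
7 | 4,4-dimethoxybut-3-en-2-one | CC(=O)C=C(OC)OC | starting material
8 | potassium 4,4-dimethoxybuta-1,3-dien-2-olate | C=C([O-])C=C(OC)OC.[K+] | intermediate
9 | 4,4-dimethoxybuta-1,3-dien-2-yl 2,4-bis(benzyloxy)-6-pentylbenzoate | CCCCCc1cc(OCc2ccccc2)cc(OCc2ccccc2)c1C(=O)OC(=C)C=C(OC)OC | intermediate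
10 | hex-2-ynoic acid | CCCC#CC(=O)O | starting material
11 | benzyl hex-2-ynoate | CCCC#CC(=O)OCc1ccccc1 | intermediate
12 | benzyl 4-{[2,4-bis(benzyloxy)-6-pentylbenzoyl]oxy}-6,6-dimethoxy-2-propylcyclohexa-1,4-diene-1-carboxylate | CCCC1=C(C(=O)OCc2ccccc2)C(OC)(OC)C=C(OC(=O)c2c(CCCCC)cc(OCc3ccccc3)cc2OCc2ccccc2)C1 | intermediate
13 | benzyl 4-{[2,4-bis(benzyloxy)-6-pentylbenzoyl]oxy}-2-methoxy-6-propylbenzoate | CCCCCc1cc(OCc2ccccc2)cc(OCc2ccccc2)c1C(=O)Oc1cc(OC)c(C(=O)OCc2ccccc2)c(CCC)c1 | intermediate
14 | 4-[(2,4-dihydroxy-6-pentylbenzoyl)oxy]-2-methoxy-6-propylbenzoic acid | CCCCCc1cc(O)cc(O)c1C(=O)Oc1cc(OC)c(C(=O)O)c(CCC)c1 | intermediate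
15 | 2-hydroxy-4-[(2,4-dihydroxy-6-pentylbenzoyl)oxy]-6-propylbenzoic acid | CCCCCc1cc(O)cc(O)c1C(=O)Oc1cc(O)c(C(=O)O)c(CCC)c1 | target

## Step count and risk

Total step count: 9. Longest linear sequence: 8 (steps 1, 2, 3, 4, 5, 7, 8, 9); step 6 is a one-step branch.

**Step 7 (key step, proposed new method).** The most likely failure is that the acyloxy diene is too weak a donor for a beta-alkyl ynoate. Thermal decomposition, polymerization or hydrolysis of the ketene acetal would then outrun the cycloaddition. Acyl transfer from the enol ester is a second possibility. The fallback uses only known chemistry and sets out from 7, 11 and 6. Ketone 7 is O-silylated (LiN(iPr)2, Me3SiCl, THF, −78 °C) to 1,1-dimethoxy-3-(trimethylsilyloxy)buta-1,3-diene F1. F1 undergoes the established cycloaddition and loss of methanol with 11 to give benzyl 2-methoxy-6-propyl-4-(trimethylsilyloxy)benzoate F2. Dilute aqueous HCl in THF converts it to benzyl 4-hydroxy-2-methoxy-6-propylbenzoate F3. The single free phenol of F3 is esterified with 6 (Et3N, DMAP, CH2Cl2), and the route is rejoined at 13.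

**Step 5.** C-acylation may compete with O-acylation. The hindered acid chloride may react so slowly that the enolate exchanges protons or condenses with 7. The ketene acetal may also be hydrolysed during isolation. The fallback sets out from 7 and 5 and avoids a basic metal enolate. The silyl dienol ether 1,1-dimethoxy-3-(trimethylsilyloxy)buta-1,3-diene F1 is made as above. Acid 5 is converted with cyanuric fluoride and pyridine to 2,4-bis(benzyloxy)-6-pentylbenzoyl fluoride F4. The two are joined by fluoride-catalysed O-acylation ([Bu4N][Ph3SiF2] cat., THF), which regenerates fluoride and gives only a volatile silyl fluoride. The route is rejoined at 9.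

**Step 9.** Demethylation may stall because the three acidic groups tie up the boron reagent and the borates are poorly soluble. The salicylic acid may decarboxylate during acidic work-up, or the depside ester may be cleaved. The fallback sets out from 13 and moves the ether cleavage ahead of the hydrogenolysis, so that the carboxyl group is still an ester. BCl3 with pentamethylbenzene as cation scavenger (CH2Cl2, −78 to 0 °C) removes the methyl ether and both aryl benzyl ethers. This gives benzyl 4-[(2,4-dihydroxy-6-pentylbenzoyl)oxy]-2-hydroxy-6-propylbenzoate F5. Hydrogenolysis (H2, 10% Pd/C, EtOAc) then gives 15. Any benzyl ester lost in the first operation also ends as 15.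

**Step 1.** Formylation may partly go to the position between the two hydroxyls, or a second formyl group may be introduced. The fallback sets out from 1 and sets the carboxyl position by halogenation of the protected arene. Benzylation (BnBr, K2CO3, DMF) gives 1,3-bis(benzyloxy)-5-pentylbenzene F6. N-bromosuccinimide in MeCN brominates next to the pentyl chain, giving 1,5-bis(benzyloxy)-2-bromo-3-pentylbenzene F7. Bromine–lithium exchange with n-BuLi (THF, −78 °C) gives [2,4-bis(benzyloxy)-6-pentylphenyl]lithium F8, which is quenched with CO2. The route is rejoined at 5, and steps 2 and 3 are no longer needed.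

## Further compounds

F1 | step 7 | 1,1-dimethoxy-3-(trimethylsilyloxy)buta-1,3-diene | C=C(O[Si](C)(C)C)C=C(OC)OC
F2 | step 7 | benzyl 2-methoxy-6-propyl-4-(trimethylsilyloxy)benzoate | CCCc1cc(O[Si](C)(C)C)cc(OC)c1C(=O)OCc1ccccc1
F3 | step 7 | benzyl 4-hydroxy-2-methoxy-6-propylbenzoate | CCCc1cc(O)cc(OC)c1C(=O)OCc1ccccc1
F4 | step 5 | 2,4-bis(benzyloxy)-6-pentylbenzoyl fluoride | CCCCCc1cc(OCc2ccccc2)cc(OCc2ccccc2)c1C(F)=O
F5 | step 9 | benzyl 4-[(2,4-dihydroxy-6-pentylbenzoyl)oxy]-2-hydroxy-6-propylbenzoate | CCCCCc1cc(O)cc(O)c1C(=O)Oc1cc(O)c(C(=O)OCc2ccccc2)c(CCC)c1
F6 | step 1 | 1,3-bis(benzyloxy)-5-pentylbenzene | CCCCCc1cc(OCc2ccccc2)cc(OCc2ccccc2)c1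
F7 | step 1 | 1,5-bis(benzyloxy)-2-bromo-3-pentylbenzene | CCCCCc1cc(OCc2ccccc2)cc(OCc2ccccc2)c1Br
F8 | step 1 | [2,4-bis(benzyloxy)-6-pentylphenyl]lithium | [Li]c1c(CCCCC)cc(OCc2ccccc2)cc1OCc1ccccc1
A1 | alternative 1 | dibenzyl malonate | O=C(CC(=O)OCc1ccccc1)OCc1ccccc1
A2 | alternative 1 | (E)-hept-3-en-2-one | CCC/C=C/C(C)=O
A3 | alternative 1 | benzyl 2,4-dioxo-6-propylcyclohexane-1-carboxylate (racemic, mixture of diastereomers) | CCCC1CC(=O)CC(=O)C1C(=O)OCc1ccccc1
A4 | alternative 1 | benzyl 2,4-dihydroxy-6-propylbenzoate | CCCc1cc(O)cc(O)c1C(=O)OCc1ccccc1
A5 | alternative 2 | 1,5-bis(benzyloxy)-2-iodo-3-pentylbenzene | CCCCCc1cc(OCc2ccccc2)cc(OCc2ccccc2)c1I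
A6 | alternative 2 | benzyl 4-{[2,4-bis(benzyloxy)-6-pentylbenzoyl]oxy}-2-hydroxy-6-propylbenzoate | CCCCCc1cc(OCc2ccccc2)cc(OCc2ccccc2)c1C(=O)Oc1cc(O)c(C(=O)OCc2ccccc2)c(CCC)c1
A7 | alternative 3 | benzyl 2-(benzyloxy)-6-propyl-4-[(3,5,7-trioxododecanoyl)oxy]benzoate | CCCCCC(=O)CC(=O)CC(=O)CC(=O)Oc1cc(OCc2ccccc2)c(C(=O)OCc2ccccc2)c(CCC)c1
A8 | alternative 3 | benzyl 2-(benzyloxy)-4-[(2,4-dihydroxy-6-pentylbenzoyl)oxy]-6-propylbenzoate | CCCCCc1cc(O)cc(O)c1C(=O)Oc1cc(OCc2ccccc2)c(C(=O)OCc2ccccc2)c(CCC)c1
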